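(The runs were generated by integration for an exercise; the scatter is artificial.)

Read the flask at 12 min and you will read a plateau: each earlier run is flat from its first reading, the summer run from 0.417 min. Partner was never read, so these readings do not show what kind of stop it is.

| flask | substrate | partner | remark | time |
|---|---|---|---|---|
| winter | 0.0070 M | 10 mM | run made earlier |  |
| summer | 0.011 M | 10 mM | run made earlier |  |
| dusk | 0.0050 M | 5 mM | run made earlier |  |
| flask | 0.0050 M | 10.0 mM |  | 12 min |

| run | time / min | substrate / % | product / % |
|---|---|---|---|
| winter | 1.00 | 19.0 | 79.9 |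
| winter | 2.00 | 19.5 | 79.4 |
| winter | 3.00 | 18.7 | 80.1 |
| winter | 4.00 | 18.9 | 79.7 |
| winter | 5.00 | 18.4 | 80.3 |
| winter | 6.00 | 19.3 | 79.3 |
| winter | 8.00 | 18.6 | 79.0 |
| summer | 0.417 | 35.4 | 62.5 |
| summer | 1.00 | 35.3 | 62.7 |
| summer | 2.00 | 35.6 | 63.1 |
| summer | 3.00 | 34.9 | 62.8 |
| summer | 4.00 | 35.5 | 62.6 |
| summer | 6.00 | 35.1 | 62.5 |
| summer | 8.00 | 35.7 | 62.8 |
| dusk | 1.33 | 30.7 | 65.0 |
| dusk | 3.00 | 30.6 | 65.7 |
| dusk | 4.00 | 30.7 | 65.3 |
| dusk | 6.00 | 30.7 | 64.8 |
| dusk | 8.00 | 30.7 | 65.9 |

(scatter of a reading: 0.3 percentage points)

1. the state of affairs at 12 min: stopped, and by what, or still going (all of the substrate has reacted / it is still moving / the partner has run out first / forward and back rates have come level)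
2. how much of the substrate has reacted by 12 min
3. how much product there is at 12 min, in percent of the substrate charged

- the reaction counts as stopped when no species that holds the substrate changes by six tenths of a point or more over the second half of the time

Product is the large thing, so reckon the small one, the miss: the share of charged substrate not in product on the plateau. Let r = c(partner)/c(substrate). Averaged over its readings, the winter run has r = 1.43 and miss 20.3 %; the summer run has r = 0.909 and miss 37.3 %. Assume ln(miss) falls in a straight line with r:

b = ln(summer miss / winter miss) / (winter r − summer r) = 1.17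

Call b the miss exponent, the fall of ln(miss) per equivalent of partner. The dusk run, not used so far, tests it: at r = 1.00, winter and b give 33.5 %, and dusk reads 34.7 %. That is close, but not exact.

The weak link is the anchor, since winter holds a different substrate charge. Dusk holds the flask's, so start there, with the flask at r = 2.00:

miss = dusk miss × exp(−b × (flask r − dusk r)) = 10.8 %

I commit to 89.2 % product, with conversion a little above it. The forecast says forward and back rates have come level, with 87 % conversion and 85.7 % product, holding that “the reaction is not limited by exhaustion”; my product is higher than its figure.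

The flask gives 89.9 % conversion and 89.0 % product at 12 min. The state there is that the partner has run out first: partner stands at 0 % of its charge, with 10 % of the substrate left.

    substrate ⇌ intermediate + leaving ligand (K = 4.30 × 10⁻⁴ M, k = 0.150 /s)
    partner + intermediate → product (k = 1600 /M/s)
    partner → decomposed reagent (k = 0.0930 /s)

The flask's miss is 11.0 %, against the 10.8 % reckoned. Now take the neighbour flask with 0.0025 M of partner, at r = 0.500: dusk and b give a miss of 62.3 %, and that neighbour flask makes 39.3 % product, a miss of 60.7 %.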